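The route rests on disconnecting ring B across C5–C10 and C6–C7: the equatorial C6 acetate, lying between the trans C5–C10 ring fusion and the tetrasubstituted C8=C9 alkene, is read as the Baeyer–Villiger product of a C6 acetyl group. One Lewis-acid intramolecular Diels–Alder reaction of an acyclic (E)-trienone therefore closes rings A and B together, sets C5, C6 and C10 and leaves the C8=C9 alkene in place. Its precursor carries a C7–C10 diene, built by directed carbomagnesiation and Suzuki coupling, the butenolide side chain already attached at C9, and a methyl enone on quaternary C4, which with C2 comes from a glutamic-acid-derived lactone.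

Key step: step 17

Remark: atoms are numbered as in the labdane skeleton of the target (C1–C20, butenolide C13–C16 with the carbonyl at C15), and 4-methoxybenzyl chloromethyl ether is assumed to be a purchasable reagent that is used fresh.

Step 1
Reactants: 1 (S)-5-(trityloxymethyl)dihydrofuran-2(3H)-one
Product: 3 (5S)-3-methyl-5-(trityloxymethyl)dihydrofuran-2(3H)-one as a C3 epimer mixture, via lithium lactone enolate 2 (not isolated)
Conditions: LiN(i-Pr)2 (1.1 equiv), THF, −78 °C; MeI, −78 to −40 °C
Reagents that add atoms: iodomethane, CI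
Why: Kinetic lactone enolate alkylation installs the future C18 methyl group, and the configuration of the new centre does not matter because it is erased when the enolate is formed again in step 2.

Step 2
Reactants: 3 (5S)-3-methyl-5-(trityloxymethyl)dihydrofuran-2(3H)-one
Product: 5 (3S,5S)-3-[(4-methoxybenzyloxy)methyl]-3-methyl-5-(trityloxymethyl)dihydrofuran-2(3H)-one, via methyl lactone lithium enolate 4 (not isolated)
Conditions: LiN(i-Pr)2 (1.2 equiv), THF, −78 °C; 4-MeOC6H4CH2OCH2Cl, −78 to −30 °C
Reagents that add atoms: 4-methoxybenzyl chloromethyl ether, COc1ccc(COCCl)cc1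
Why: Diastereoselective enolate alkylation of a γ-substituted butyrolactone, in which the planar enolate is shielded on one face by the bulky trityloxymethyl group so that the reactive chloromethyl ether enters anti to it and fixes quaternary C4 with the PMB-oxymethyl carbon (future C5) trans to the C2 substituent.

Step 3
Reactants: 5 (3S,5S)-3-[(4-methoxybenzyloxy)methyl]-3-methyl-5-(trityloxymethyl)dihydrofuran-2(3H)-one
Product: 6 (3S,5S)-5-(hydroxymethyl)-3-[(4-methoxybenzyloxy)methyl]-3-methyldihydrofuran-2(3H)-one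
Conditions: TsOH·H2O (cat.), MeOH/CH2Cl2, rt
Reagents that add atoms: none
Why: Acid-catalysed trityl ether solvolysis through the stabilised trityl cation, which methanol traps, is much faster than any reaction of the PMB ether or the γ-lactone under these mild conditions.

Step 4
Reactants: 6 (3S,5S)-5-(hydroxymethyl)-3-[(4-methoxybenzyloxy)methyl]-3-methyldihydrofuran-2(3H)-one
Product: 7 [(2S,4S)-4-[(4-methoxybenzyloxy)methyl]-4-methyl-5-oxotetrahydrofuran-2-yl]methyl 4-methylbenzenesulfonate
Conditions: TsCl, Et3N, DMAP (cat.), CH2Cl2, 0 °C to rt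
Reagents that add atoms: p-toluenesulfonyl chloride, Cc1ccc(cc1)S(=O)(=O)Cl
Why: Standard sulfonylation of an unhindered primary alcohol, which touches no stereocentre.

Step 5
Reactants: 7 [(2S,4S)-4-[(4-methoxybenzyloxy)methyl]-4-methyl-5-oxotetrahydrofuran-2-yl]methyl 4-methylbenzenesulfonate
Product: 9 methyl (2S)-2-[(4-methoxybenzyloxy)methyl]-2-methyl-3-[(2S)-oxiran-2-yl]propanoate, via ring-opened sodium alkoxide 8 (not isolated)
Conditions: NaOMe (1.1 equiv), MeOH, 0 °C to rt
Reagents that add atoms: sodium methoxide, C[O-].[Na+]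
Why: Lactone methanolysis followed by intramolecular Williamson etherification (3-exo-tet), in which the released C2 alkoxide displaces the neighbouring primary tosylate so that the C2–O bond is never broken and C2 keeps its configuration.

Step 6
Reactants: 9 methyl (2S)-2-[(4-methoxybenzyloxy)methyl]-2-methyl-3-[(2S)-oxiran-2-yl]propanoate; 10 tert-butyl(but-3-yn-1-yloxy)dimethylsilane
Product: 13 (3S,5R)-5-[5-(tert-butyldimethylsilyloxy)pent-2-yn-1-yl]-3-[(4-methoxybenzyloxy)methyl]-3-methyldihydrofuran-2(3H)-one, via lithium acetylide 11 (not isolated), via hydroxy ester 12 (not isolated)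
Conditions: 10 (2 equiv), n-BuLi, THF, −78 °C; BF3·OEt2, then 9, −78 °C; aq. NH4Cl; then PPTS (cat.), CH2Cl2, rt
Reagents that add atoms: none
Why: Yamaguchi–Hirao alkynylation, in which the lithium acetylide and BF3 open the monosubstituted epoxide by SN2 attack at the terminal carbon C1 at −78 °C while the hindered neopentyl-type ester stays inert, after which the γ-hydroxy ester closes to the five-membered lactone under mild acid with C2 untouched.

Step 7
Reactants: 13 (3S,5R)-5-[5-(tert-butyldimethylsilyloxy)pent-2-yn-1-yl]-3-[(4-methoxybenzyloxy)methyl]-3-methyldihydrofuran-2(3H)-one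
Product: 14 (2R,4R)-9-(tert-butyldimethylsilyloxy)-2-[(4-methoxybenzyloxy)methyl]-2-methylnon-6-yne-1,4-diol
Conditions: LiAlH4, THF, 0 °C
Reagents that add atoms: none
Why: Hydride reduction of a lactone to the diol (C2–OH and C19–OH), to which the PMB and TBS ethers and the isolated alkyne are inert at 0 °C.

Step 8
Reactants: 14 (2R,4R)-9-(tert-butyldimethylsilyloxy)-2-[(4-methoxybenzyloxy)methyl]-2-methylnon-6-yne-1,4-diol
Product: 15 (2S,4R)-9-(tert-butyldimethylsilyloxy)-2-[(4-methoxybenzyloxy)methyl]-2-methyl-1,4-bis(triisopropylsilyloxy)non-6-yne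
Conditions: TIPSOTf (2.5 equiv), 2,6-lutidine, CH2Cl2, 0 °C to rt
Reagents that add atoms: triisopropylsilyl trifluoromethanesulfonate, CC(C)[Si](OS(=O)(=O)C(F)(F)F)(C(C)C)C(C)C
Why: Silylation with a silyl triflate is forceful enough for both the secondary C2 hydroxyl and the neopentyl C19 hydroxyl, and the hindered base keeps the medium safe for the TBS and PMB ethers.

Step 9
Reactants: 15 (2S,4R)-9-(tert-butyldimethylsilyloxy)-2-[(4-methoxybenzyloxy)methyl]-2-methyl-1,4-bis(triisopropylsilyloxy)non-6-yne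
Product: 16 (6R,8S)-9-[(4-methoxybenzyl)oxy]-8-methyl-6-[(triisopropylsilyl)oxy]-8-{[(triisopropylsilyl)oxy]methyl}non-3-yn-1-ol
Conditions: PPTS (cat.), MeOH, rt
Reagents that add atoms: none
Why: Acid-catalysed methanolysis of silyl ethers is governed by steric access, so the unhindered primary TBS ether at C12 is cleaved well before the secondary and neopentyl TIPS ethers, and the PMB ether is stable.

Step 10
Reactants: 16 (6R,8S)-9-[(4-methoxybenzyl)oxy]-8-methyl-6-[(triisopropylsilyl)oxy]-8-{[(triisopropylsilyl)oxy]methyl}non-3-yn-1-ol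
Product: 18 (3E,6S,8S)-3-iodo-9-[(4-methoxybenzyl)oxy]-4,8-dimethyl-6-[(triisopropylsilyl)oxy]-8-{[(triisopropylsilyl)oxy]methyl}non-3-en-1-ol (I on C9 cis to CH3 on C10), via alkenylmagnesium chelate 17 (not isolated)
Conditions: MeMgBr (5 equiv), Fe(acac)3 (cat.), dppe (cat.), THF, −78 to 0 °C; then I2, THF, −78 °C to rt
Reagents that add atoms: methylmagnesium bromide, C[Mg]Br; iodine, [I][I]
Why: Alkoxide-directed iron-catalysed syn carbomagnesiation of a homopropargylic alcohol delivers methyl to the distal alkyne carbon C10 and leaves magnesium on C9 in a five-membered chelate, and iodinolysis of the alkenyl–magnesium bond with retention then gives the tetrasubstituted iodide whose cis CH3/I arrangement fixes the C9=C10 geometry that the diene needs.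

Step 11
Reactants: 18 (3E,6S,8S)-3-iodo-9-[(4-methoxybenzyl)oxy]-4,8-dimethyl-6-[(triisopropylsilyl)oxy]-8-{[(triisopropylsilyl)oxy]methyl}non-3-en-1-ol; 19 isopropenylboronic acid pinacol ester
Product: 20 (3E,6R,8S)-9-[(4-methoxybenzyl)oxy]-4,8-dimethyl-3-(prop-1-en-2-yl)-6-[(triisopropylsilyl)oxy]-8-{[(triisopropylsilyl)oxy]methyl}non-3-en-1-ol (isopropenyl on C9 cis to CH3 on C10)
Conditions: 19 (2 equiv), Pd(dppf)Cl2 (cat.), Cs2CO3, THF/H2O, 60 °C
Reagents that add atoms: none
Why: Suzuki–Miyaura coupling proceeds with retention of geometry at the alkenyl iodide, so the isopropenyl group (C7, C8, C17) ends cis to the C10 methyl, and the ferrocenyl bisphosphine catalyst copes with the tetrasubstituted iodide and tolerates the free alcohol.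

Step 12
Reactants: 20 (3E,6R,8S)-9-[(4-methoxybenzyl)oxy]-4,8-dimethyl-3-(prop-1-en-2-yl)-6-[(triisopropylsilyl)oxy]-8-{[(triisopropylsilyl)oxy]methyl}non-3-en-1-ol
Product: 21 the C12 iodide of dienol 20 (CH2CH2I on C9, diene geometry and both stereocentres unchanged)
Conditions: I2, PPh3, imidazole, CH2Cl2, 0 °C
Reagents that add atoms: iodine, [I][I]
Why: Appel-type iodination converts the unhindered primary alcohol by SN2 displacement of its alkoxyphosphonium ion under imidazole-buffered conditions that leave the acid-sensitive diene and the silyl and PMB ethers alone.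

Step 13
Reactants: 21 the C12 iodide of dienol 20; 22 4-bromofuran-2(5H)-one
Product: 24 the diene butenolide in which C12 is bonded to C4 of furan-2(5H)-one (C5–OPMB and C2 and C19 TIPS ethers kept), via alkylzinc iodide 23 (not isolated)
Conditions: Zn dust (activated), LiCl, THF, 40 °C; then 22, Pd(dppf)Cl2 (cat.), THF, rt to 45 °C
Reagents that add atoms: none
Why: Negishi coupling, in which zinc inserts into the primary C–I bond to give a homoallylic zinc reagent with no β-leaving group, and zerovalent palladium carrying the wide-bite-angle dppf ligand joins it to the vinylogous acyl bromide faster than β-hydride elimination, forming the C12–C13 bond with the butenolide intact.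

Step 14
Reactants: 24 the diene butenolide PMB ether
Product: 25 the C5 primary alcohol (24 without the PMB group)
Conditions: DDQ (1.2 equiv), CH2Cl2/aq. NaH2PO4–Na2HPO4 (pH 7), 0 °C
Reagents that add atoms: none
Why: Oxidative PMB ether cleavage, in which DDQ removes hydride from the electron-rich benzylic position and water collapses the oxocarbenium ion to anisaldehyde and the free alcohol, run cold, buffered and with little excess oxidant to spare the twisted diene.

Step 15
Reactants: 25 the C5 primary alcohol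
Product: 26 the C5 aldehyde (formyl group on quaternary C4)
Conditions: Dess–Martin periodinane, NaHCO3, CH2Cl2, 0 °C to rt
Reagents that add atoms: none
Why: Dess–Martin oxidation is neutral when buffered, and the aldehyde formed can neither enolise nor epimerise because C4 is quaternary.

Step 16
Reactants: 26 the C5 aldehyde; 27 1-(triphenylphosphoranylidene)propan-2-one
Product: 28 the acyclic (E)-trienone (C4–CH=CH–C(O)CH3 with the C7–C10 diene and the butenolide side chain, C2 R and C4 S)
Conditions: 27 (3 equiv), toluene, 90 °C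
Reagents that add atoms: none
Why: Wittig olefination with a stabilised acyl ylide is reliably (E)-selective and tolerates the lactone, and the temperature needed by the neopentyl aldehyde is kept moderate so that neither uncatalysed cyclisation of the hindered trienone nor a 1,5-hydrogen shift in the diene should intervene.

Step 17
Reactants: 28 the acyclic (E)-trienone
Product: 29 (2R,4S,5R,6S,10S)-6-acetyl-2,19-bis(triisopropylsilyloxy)labda-8,13-dien-15,16-olide (trans-decalin, 6α-acetyl, H-5 α, C20 β)
Conditions: Me2AlCl (2.5 equiv), CH2Cl2, −78 to −20 °C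
Reagents that add atoms: none
Why: Me2AlCl binds the acetyl oxygen (the excess is taken up by the butenolide carbonyl) and the activated (E)-enone engages the tetraalkyl diene in a concerted but asynchronous [4+2] cycloaddition in which the C5–C10 bond leads, with positive charge building at tertiary C9, and the C6–C7 bond follows. The closest known reaction type is the Lewis-acid-promoted type 1 intramolecular Diels–Alder reaction of terminally activated (E)-1,7,9-decatrien-3-ones, which gives trans-fused decalins through the endo transition state. Ring A closes as a six-membered carbocycle by the C5–C10 bond through the four-carbon tether C1–C4 held in a chair, and ring B is the cyclohexene created by the cycloaddition itself, with the C8=C9 alkene left exactly where the target has it. C5, C6 and C10 are set relative to one another by the (E)-enone geometry and the endo position of the aluminium-bound acetyl group, which give the trans ring fusion and the equatorial 6α-acetyl group, while C2 and C4 choose the diene face because only one chair places the C2 silyloxy group equatorial and the C4 silyloxymethyl group axial, the other forcing the silyloxy group, C18 and C20 into a triple syn-axial array. The step therefore needs endo and diene-face selectivity and a rate that outruns side reactions, which the substrate supports through an electron-rich diene whose C9=C10 geometry puts the tether outside and only C20 inside, a quaternary C4 that adds a gem-dialkyl effect and removes any enolisable position next to the enone, and low-temperature activation at which a 1,5-hydrogen shift from C20 cannot compete.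

Step 18
Reactants: 29 (2R,4S,5R,6S,10S)-6-acetyl-2,19-bis(triisopropylsilyloxy)labda-8,13-dien-15,16-olide
Product: 30 (2R,4S,5R,6S,10S)-6-acetoxy-2,19-bis(triisopropylsilyloxy)labda-8,13-dien-15,16-olide
Conditions: Me3SiOOSiMe3 (3 equiv), SnCl4 (cat.), trans-cyclohexane-1,2-diamine (cat.), 4 Å MS, CH2Cl2, 0 °C to rt
Reagents that add atoms: bis(trimethylsilyl) peroxide, C[Si](C)(C)OO[Si](C)(C)C
Why: Baeyer–Villiger oxidation with a Lewis-acid-activated silyl peroxide, in which the secondary carbon C6 migrates in preference to methyl with retention of configuration to give the 6α-acetate, while this reagent, unlike a peracid, should not epoxidise the tetrasubstituted C8=C9 alkene.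

Step 19
Reactants: 30 (2R,4S,5R,6S,10S)-6-acetoxy-2,19-bis(triisopropylsilyloxy)labda-8,13-dien-15,16-olide
Product: 31 CNP0231903.1, (2R,4S,5R,6S,10S)-6-acetoxy-2,19-dihydroxylabda-8,13-dien-15,16-olide
Conditions: HF·pyridine, pyridine/THF, 0 °C to rt
Reagents that add atoms: none
Why: Fluoride-mediated desilylation under mildly acidic conditions removes both TIPS ethers without the acetate hydrolysis, acyl migration or butenolide opening that a basic fluoride source could cause.

Compound list
1 | (S)-5-(trityloxymethyl)dihydrofuran-2(3H)-one | O=C1CC[C@@H](COC(c2ccccc2)(c2ccccc2)c2ccccc2)O1 | starting material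
2 | lithium enolate of lactone 1 (5S) | c1ccccc1C(c1ccccc1)(c1ccccc1)OC[C@@H]1CC=C(O[Li])O1 | intermediate
3 | (5S)-3-methyl-5-(trityloxymethyl)dihydrofuran-2(3H)-one, C3 epimer mixture | c1ccccc1C(c1ccccc1)(c1ccccc1)OC[C@@H]1CC(C)C(=O)O1 | intermediate
4 | lithium enolate of methyl lactone 3 (5S) | c1ccccc1C(c1ccccc1)(c1ccccc1)OC[C@@H]1CC(C)=C(O[Li])O1 | intermediate
5 | (3S,5S)-3-[(4-methoxybenzyloxy)methyl]-3-methyl-5-(trityloxymethyl)dihydrofuran-2(3H)-one (PMB-oxymethyl trans to trityloxymethyl) | c1ccccc1C(c1ccccc1)(c1ccccc1)OC[C@@H]1C[C@@](C)(COCc2ccc(OC)cc2)C(=O)O1 | intermediate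
6 | (3S,5S)-5-(hydroxymethyl)-3-[(4-methoxybenzyloxy)methyl]-3-methyldihydrofuran-2(3H)-one | OC[C@@H]1C[C@@](C)(COCc2ccc(OC)cc2)C(=O)O1 | intermediate
7 | [(2S,4S)-4-[(4-methoxybenzyloxy)methyl]-4-methyl-5-oxotetrahydrofuran-2-yl]methyl 4-methylbenzenesulfonate | Cc1ccc(cc1)S(=O)(=O)OC[C@@H]1C[C@@](C)(COCc2ccc(OC)cc2)C(=O)O1 | intermediate
8 | sodium (2S,4S)-5-methoxy-4-[(4-methoxybenzyloxy)methyl]-4-methyl-5-oxo-1-(tosyloxy)pentan-2-olate | COC(=O)[C@](C)(COCc1ccc(OC)cc1)C[C@H]([O-])COS(=O)(=O)c1ccc(C)cc1.[Na+] | intermediate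
9 | methyl (2S)-2-[(4-methoxybenzyloxy)methyl]-2-methyl-3-[(2S)-oxiran-2-yl]propanoate | COC(=O)[C@](C)(COCc1ccc(OC)cc1)C[C@H]1CO1 | intermediate
10 | tert-butyl(but-3-yn-1-yloxy)dimethylsilane | C#CCCO[Si](C)(C)C(C)(C)C | starting material
11 | [4-(tert-butyldimethylsilyloxy)but-1-yn-1-yl]lithium | [Li]C#CCCO[Si](C)(C)C(C)(C)C | intermediate
12 | methyl (2S,4R)-9-(tert-butyldimethylsilyloxy)-4-hydroxy-2-[(4-methoxybenzyloxy)methyl]-2-methylnon-6-ynoate | COC(=O)[C@](C)(COCc1ccc(OC)cc1)C[C@H](O)CC#CCCO[Si](C)(C)C(C)(C)C | intermediate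
13 | (3S,5R)-5-[5-(tert-butyldimethylsilyloxy)pent-2-yn-1-yl]-3-[(4-methoxybenzyloxy)methyl]-3-methyldihydrofuran-2(3H)-one | CC(C)(C)[Si](C)(C)OCCC#CC[C@@H]1C[C@@](C)(COCc2ccc(OC)cc2)C(=O)O1 | intermediate
14 | (2R,4R)-9-(tert-butyldimethylsilyloxy)-2-[(4-methoxybenzyloxy)methyl]-2-methylnon-6-yne-1,4-diol | CC(C)(C)[Si](C)(C)OCCC#CC[C@@H](O)C[C@](C)(CO)COCc1ccc(OC)cc1 | intermediate
15 | (2S,4R)-9-(tert-butyldimethylsilyloxy)-2-[(4-methoxybenzyloxy)methyl]-2-methyl-1,4-bis(triisopropylsilyloxy)non-6-yne | CC(C)(C)[Si](C)(C)OCCC#CC[C@@H](O[Si](C(C)C)(C(C)C)C(C)C)C[C@](C)(CO[Si](C(C)C)(C(C)C)C(C)C)COCc1ccc(OC)cc1 | intermediate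
16 | (6R,8S)-9-[(4-methoxybenzyl)oxy]-8-methyl-6-[(triisopropylsilyl)oxy]-8-{[(triisopropylsilyl)oxy]methyl}non-3-yn-1-ol | OCCC#CC[C@@H](O[Si](C(C)C)(C(C)C)C(C)C)C[C@](C)(CO[Si](C(C)C)(C(C)C)C(C)C)COCc1ccc(OC)cc1 | intermediate
17 | alkenylmagnesium chelate of 16 (five-membered O–Mg–C9 ring, CH3 on C10 cis to Mg, stereocentres as in 16) | C/C(C[C@@H](O[Si](C(C)C)(C(C)C)C(C)C)C[C@](C)(CO[Si](C(C)C)(C(C)C)C(C)C)COCc1ccc(OC)cc1)=C(/CCO2)[Mg]2 | intermediate
18 | (3E,6S,8S)-3-iodo-9-[(4-methoxybenzyl)oxy]-4,8-dimethyl-6-[(triisopropylsilyl)oxy]-8-{[(triisopropylsilyl)oxy]methyl}non-3-en-1-ol (I cis to CH3) | OCCC(/I)=C(/C)C[C@@H](O[Si](C(C)C)(C(C)C)C(C)C)C[C@](C)(CO[Si](C(C)C)(C(C)C)C(C)C)COCc1ccc(OC)cc1 | intermediate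
19 | isopropenylboronic acid pinacol ester | CC(=C)B1OC(C)(C)C(C)(C)O1 | starting material
20 | (3E,6R,8S)-9-[(4-methoxybenzyl)oxy]-4,8-dimethyl-3-(prop-1-en-2-yl)-6-[(triisopropylsilyl)oxy]-8-{[(triisopropylsilyl)oxy]methyl}non-3-en-1-ol (isopropenyl cis to CH3) | OCCC(/C(C)=C)=C(/C)C[C@@H](O[Si](C(C)C)(C(C)C)C(C)C)C[C@](C)(CO[Si](C(C)C)(C(C)C)C(C)C)COCc1ccc(OC)cc1 | intermediate
21 | C12 iodide of dienol 20 (same diene geometry, C2 R, C4 S) | ICCC(/C(C)=C)=C(/C)C[C@@H](O[Si](C(C)C)(C(C)C)C(C)C)C[C@](C)(CO[Si](C(C)C)(C(C)C)C(C)C)COCc1ccc(OC)cc1 | intermediate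
22 | 4-bromofuran-2(5H)-one | BrC1=CC(=O)OC1 | starting material
23 | alkylzinc iodide from 21 (C12–ZnI) | I[Zn]CCC(/C(C)=C)=C(/C)C[C@@H](O[Si](C(C)C)(C(C)C)C(C)C)C[C@](C)(CO[Si](C(C)C)(C(C)C)C(C)C)COCc1ccc(OC)cc1 | intermediate
24 | diene butenolide: 20 with the C12 hydroxyl replaced by the 5-oxo-2,5-dihydrofuran-3-yl group, C5–OPMB, C2 R, C4 S | O=C1OCC(CCC(/C(C)=C)=C(/C)C[C@@H](O[Si](C(C)C)(C(C)C)C(C)C)C[C@](C)(CO[Si](C(C)C)(C(C)C)C(C)C)COCc2ccc(OC)cc2)=C1 | intermediate
25 | C5 primary alcohol: 24 without the PMB group, C2 R, C4 S | O=C1OCC(CCC(/C(C)=C)=C(/C)C[C@@H](O[Si](C(C)C)(C(C)C)C(C)C)C[C@](C)(CO[Si](C(C)C)(C(C)C)C(C)C)CO)=C1 | intermediate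
26 | C5 aldehyde of 25, C2 R, C4 R | O=C1OCC(CCC(/C(C)=C)=C(/C)C[C@@H](O[Si](C(C)C)(C(C)C)C(C)C)C[C@](C)(CO[Si](C(C)C)(C(C)C)C(C)C)C=O)=C1 | intermediate
27 | 1-(triphenylphosphoranylidene)propan-2-one | CC(=O)C=P(c1ccccc1)(c1ccccc1)c1ccccc1 | starting material
28 | acyclic (E)-trienone: C4–CH=CH–C(O)CH3, C7=C8(CH3)–C9=C10(CH3) diene with CH3 on C10 cis to C8, butenolide on C12, C2 R, C4 S | C=C(C)/C(CCC1=CC(=O)OC1)=C(\C)C[C@@H](O[Si](C(C)C)(C(C)C)C(C)C)C[C@](C)(CO[Si](C(C)C)(C(C)C)C(C)C)/C=C/C(C)=O | intermediate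
29 | (2R,4S,5R,6S,10S)-6-acetyl-2,19-bis(triisopropylsilyloxy)labda-8,13-dien-15,16-olide (6α-acetyl, trans-decalin) | CC(=O)[C@H]1CC(C)=C(CCC2=CC(=O)OC2)[C@@]2(C)C[C@@H](O[Si](C(C)C)(C(C)C)C(C)C)C[C@](C)(CO[Si](C(C)C)(C(C)C)C(C)C)[C@H]12 | intermediate
30 | (2R,4S,5R,6S,10S)-6-acetoxy-2,19-bis(triisopropylsilyloxy)labda-8,13-dien-15,16-olide | CC(=O)O[C@H]1CC(C)=C(CCC2=CC(=O)OC2)[C@@]2(C)C[C@@H](O[Si](C(C)C)(C(C)C)C(C)C)C[C@](C)(CO[Si](C(C)C)(C(C)C)C(C)C)[C@H]12 | intermediate
31 | CNP0231903.1, (2R,4S,5R,6S,10S)-6-acetoxy-2,19-dihydroxylabda-8,13-dien-15,16-olide (6α-OAc, 2α-OH, H-5 α, C20 β) | CC(=O)O[C@H]1CC(C)=C(CCC2=CC(=O)OC2)[C@@]2(C)C[C@@H](O)C[C@](C)(CO)[C@H]12 | target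

Total step count: 19. Longest linear sequence: 19 steps, from lactone 1; compounds 10, 19, 22 and 27 are bought.

Steps most likely to fail

Step 17. The fully substituted diene terminus, with C20 on the inside, may react too slowly under neutral Lewis-acid activation. Cationic cyclisation with proton loss, oligomerisation or erosion of endo selectivity could then take over. The fallback forms the same two bonds but changes the dienophile from an aluminium-bound enone to a cationic one (ionic Diels–Alder reaction of a 2-vinyl-1,3-dioxolane). It sets out from trienone 28, which is ketalised with 1,2-bis(trimethylsilyloxy)ethane and catalytic Me3SiOTf in CH2Cl2 at −78 °C to give trienone ethylene ketal F1; no double-bond migration is possible because C4 is quaternary. Catalytic TfOH at −78 to −40 °C should ionise the dioxolane to the 2-alkoxyallyl cation, a far more electrophilic partner, which cyclises and recloses to decalin ethylene ketal F2. PPTS in wet acetone then frees the ketone and returns to 29; a brief DBU treatment would correct any C6 epimer to the equatorial 6α-acetyl compound.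

Step 18. Chemoselectivity may be lost: oxidation of the electron-rich tetrasubstituted C8=C9 alkene, or acid-induced migration of that alkene, may outpace oxygen insertion at the hindered ketone. The fallback accepts the alkene oxidation and uses it as temporary protection. From ketone 29, mCPBA/NaHCO3 in CH2Cl2 at 0 °C should epoxidise the alkene from the less hindered α face to give 8α,9α-epoxy ketone F3. Buffered trifluoroperacetic acid ((CF3CO)2O, urea–H2O2, Na2HPO4, CH2Cl2, 0 °C) then performs the Baeyer–Villiger step with retention at C6 to give 8α,9α-epoxy acetate F4. Deoxygenation with Cp2TiCl (from Cp2TiCl2 and Zn, THF, rt) regenerates the C8=C9 alkene and returns to 30: trivalent titanium opens the epoxide to a tertiary radical, a second equivalent traps it, and the β-titanoxy organotitanium eliminates.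

Step 14. Over-oxidation is the risk: DDQ may attack the electron-rich diene by charge-transfer oxidation, allylic hydride abstraction or cycloaddition in competition with the PMB ether. The fallback moves the oxidative deprotection in front of diene formation. From vinyl iodide 18, DDQ under the conditions of step 14 gives iodo diol F5, and Suzuki coupling with 19 as in step 11 gives dienediol F6. Appel iodination with 1.05 equiv of reagent at 0 °C should take only the unhindered C12 hydroxyl and leave the neopentyl C5 hydroxyl, giving iodo alcohol F7. Et3SiCl/imidazole gives triethylsilyl ether F8, and zinc insertion gives alkylzinc iodide F9, which is coupled with 22 as in step 13 to give butenolide triethylsilyl ether F10. PPTS in MeOH at 0 °C removes the primary triethylsilyl group in the presence of both TIPS ethers and returns to alcohol 25.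

Further compounds
F1 | step 17 | trienone ethylene ketal (2-methyl-1,3-dioxolane of 28) | C=C(C)/C(CCC1=CC(=O)OC1)=C(\C)C[C@@H](O[Si](C(C)C)(C(C)C)C(C)C)C[C@](C)(CO[Si](C(C)C)(C(C)C)C(C)C)/C=C/C1(C)OCCO1
F2 | step 17 | decalin ethylene ketal (2-methyl-1,3-dioxolane of 29) | CC1(OCCO1)[C@H]1CC(C)=C(CCC2=CC(=O)OC2)[C@@]2(C)C[C@@H](O[Si](C(C)C)(C(C)C)C(C)C)C[C@](C)(CO[Si](C(C)C)(C(C)C)C(C)C)[C@H]12
F3 | step 18 | 8α,9α-epoxy ketone (epoxide of 29) | CC(=O)[C@H]1C[C@@]3(C)O[C@@]3(CCC2=CC(=O)OC2)[C@@]2(C)C[C@@H](O[Si](C(C)C)(C(C)C)C(C)C)C[C@](C)(CO[Si](C(C)C)(C(C)C)C(C)C)[C@H]12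
F4 | step 18 | 8α,9α-epoxy acetate (epoxide of 30) | CC(=O)O[C@H]1C[C@@]3(C)O[C@@]3(CCC2=CC(=O)OC2)[C@@]2(C)C[C@@H](O[Si](C(C)C)(C(C)C)C(C)C)C[C@](C)(CO[Si](C(C)C)(C(C)C)C(C)C)[C@H]12
F5 | step 14 | iodo diol (18 without the PMB group) | OCCC(/I)=C(/C)C[C@@H](O[Si](C(C)C)(C(C)C)C(C)C)C[C@](C)(CO[Si](C(C)C)(C(C)C)C(C)C)CO
F6 | step 14 | dienediol (20 without the PMB group) | OCCC(/C(C)=C)=C(/C)C[C@@H](O[Si](C(C)C)(C(C)C)C(C)C)C[C@](C)(CO[Si](C(C)C)(C(C)C)C(C)C)CO
F7 | step 14 | iodo alcohol (C12 iodide, free C5 hydroxyl) | ICCC(/C(C)=C)=C(/C)C[C@@H](O[Si](C(C)C)(C(C)C)C(C)C)C[C@](C)(CO[Si](C(C)C)(C(C)C)C(C)C)CO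
F8 | step 14 | triethylsilyl ether of F7 (C5–OSiEt3) | ICCC(/C(C)=C)=C(/C)C[C@@H](O[Si](C(C)C)(C(C)C)C(C)C)C[C@](C)(CO[Si](C(C)C)(C(C)C)C(C)C)CO[Si](CC)(CC)CC
F9 | step 14 | alkylzinc iodide from F8 | I[Zn]CCC(/C(C)=C)=C(/C)C[C@@H](O[Si](C(C)C)(C(C)C)C(C)C)C[C@](C)(CO[Si](C(C)C)(C(C)C)C(C)C)CO[Si](CC)(CC)CC
F10 | step 14 | butenolide triethylsilyl ether (25 as its C5–OSiEt3 ether) | O=C1OCC(CCC(/C(C)=C)=C(/C)C[C@@H](O[Si](C(C)C)(C(C)C)C(C)C)C[C@](C)(CO[Si](C(C)C)(C(C)C)C(C)C)CO[Si](CC)(CC)CC)=C1
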